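# Proposed total synthesis of betaethrin H

## Analysis of the target

Betaethrin H (16) is a diaryl ether: two benzene rings joined by one oxygen, with no further ring and no stereocentre. Ring A (C1–C6) carries the hexadecanoyloxymethyl group at C1, the ether oxygen at C2, a free OH at C3 and OCH3 at C5. Ring B (C1'–C6') carries the ether oxygen at C1', OH at C3' and CH3 at C5'. The bond that decides the synthesis is C2–O–C1'. On the ring A side the oxygen is flanked by two ortho substituents (C1, C3) and lies para to the donor at C5; on the ring B side C1' is meta to both OH and CH3 and has no activation for aromatic substitution. The feature that invites the chosen move is the 1,3,5-pattern of ring B: O at C1', O at C3' and CH3 at C5' are the two oxygens and the methyl group of 5-methylcyclohexane-1,3-dione (7). Ring B can therefore be carried as a cyclohexenone, in which C1' is an electrophilic enone β-carbon and C3'–O is a ketone, and aromatized late. Four oxygen functions (aryl ether, methyl ether, two phenols) must be told apart next to one aliphatic ester. The sensitive groups are: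
- the primary benzylic ester, which is labile to base and hydrogenolysis and, being ortho to the ether oxygen, can ionise in acid and close onto the electron-rich ring B to a xanthene;
- the oxidisable resorcinol-type ring B;
- any 2-hydroxybenzyl ester intermediate, which would eliminate to an ortho-quinone methide under base.

## Retrosynthetic reasoning

**16 ⇒ 15.** The last disconnection is the O–H bond at C3, which is carried as a methoxymethyl acetal. This cap is chosen because it survives peracid, carbonate, hydride, an amide base and divalent palladium, and leaves under dilute acid that does not ionise the benzylic ester. The forward step only has to hydrolyse one phenolic acetal.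

**15 ⇒ 12 (through 14 and 13).** Ring B is taken back to a cyclohexenone: the two ring C=C bonds C3'=C4' and C5'=C6' are removed, so that C3'–OH becomes a ketone and C1'–O an enol ether. Two things are gained. The C3' oxygen is masked as a carbonyl while the ester is made, so no phenol competes for the acyl group. The ether bond also becomes a bond to an enone β-carbon, which can be made by addition–elimination. The forward reaction is a ketone dehydrogenation at C4'–C5' followed by tautomerisation.

**12 ⇒ 10 + 11, and 10 ⇒ 9.** The ester C–O bond is cut to the benzylic alcohol 10 and the acid chloride 11; 10 goes back to aldehyde 9. The C1 carbon is kept at the aldehyde level through the coupling for two reasons. A free or acylated CH2O group ortho to a phenoxide would open quinone methide or acyl/enone transfer pathways. The formyl group also makes the C2 phenol acidic enough for a mild base.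

**9 ⇒ 6 + 8 (key disconnection).** The O–C1' bond is cut. This is the only bond between the two halves, and it is cut at the cyclohexenone level, not between two arenes. The forward reaction must deliver the hindered C2 oxygen of 6 to C1' of the β-chloroenone 8 with loss of chloride. It forms the hardest bond of the target and brings in all six ring B carbons with the C3' oxygen and the C5' methyl group already in place.

**8 ⇒ 7.** The C1'–Cl bond goes back to the enol of the symmetrical dione 7, so only one chloroenone can form.

**6 ⇒ 4 (through 5) ⇒ 2 (through 3) ⇒ 1.** The formyl C–C bond at C1 is cut first. Phenol 4 has a single free ortho position, so an ortho-specific formylation can only give 6. The C2–OH of 4 is traced to the formyl group of 2 by aryl migration to oxygen, which places the free OH para to OCH3 and next to the capped oxygen. 2 is the acetal of the one OH of commercial 1. No step in this branch has a regiochemical choice.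

## Alternatives that were turned down

Alternative 1: The textbook disconnection cuts C2–O between two finished arenes. The forward key step would be a nucleophilic aromatic substitution (or its copper-catalysed Ullmann variant) of orcinol A1 on 3-(benzyloxy)-2-fluoro-5-methoxybenzaldehyde A2, the ortho-formyl group activating C2, to give diaryl ether A3. It was turned down for these reasons:
- C2 of A2 lies between two ortho substituents and para to the C5 methoxy donor, which raises the barrier to the anionic σ-adduct (or to metal insertion and reductive elimination).
- A1 has two equivalent OH groups and nucleophilic ring carbons, so double arylation and C-arylation compete unless it is used in large excess.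
- A2 is not an article of commerce and needs its own multi-step synthesis, so nothing is saved in step count.
- The reverse polarity (phenol 6 with a halogenated ring B) needs an unactivated aryl halide and a protecting group on ring B; it is kept only as a fallback.

Alternative 2: Ring B as an aryne, cutting C1'–O and C2'–H. The ortho-silylaryl triflate A4, treated with a fluoride source in the presence of 6, would give an aryne across C1'–C2'. The phenoxide should add at C1', away from the inductively withdrawing benzyloxy group at C3', and protonation at C2' would give diaryl ether A5. It was turned down for these reasons: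
- A4 needs four to five steps from a symmetrical resorcinol (mono-etherification, carbamate, ortho-silylation, triflation), which is more than the bond is worth.
- The aryl anion at C2' sits where a six-membered closure onto the formyl carbon of ring A is possible, so xanthenol formation competes with protonation.
- The second aryne carbon must end as C–H, so the ability of an aryne to take up two substituents is not used.
- Removal of the benzyl ether by hydrogenolysis would later collide with the benzylic ester.

Alternative 3: Ring B from a pyrylium ring by ring opening and closure. 2,6-Dimethyl-4H-pyran-4-one A6 would be activated at C4 with a sulfonic anhydride and substituted by 6 to give the 4-aryloxypyrylium salt A7. Aqueous alkali would add at C2, open the ring to an enedione and close it again by intramolecular aldol condensation to the 3-aryloxy-5-methylphenol, with no redox step. It was turned down for these reasons: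
- Hydroxide can equally add at C4 of A7, the carbon that carries the best leaving group, which returns A6 and 6 and so breaks the bond just made.
- Nothing in the substrate biases C2 over C4.
- The hot alkali needed for the aldol closure does not fit the formyl group of ring A.
- The cyclohexenone route uses the same logic (ether bond made at a non-aromatic carbon) with well-precedented steps, at the price of one dehydrogenation.

Key step: step 5

Remark on the chemistry: compounds 8, 9, 10, 12 and 13 carry one stereocentre (C5', the methyl-bearing ring carbon) and are used as racemates; this centre becomes an aromatic carbon in step 8, so nothing has to be controlled.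

## Route

Step 1
Reactants: 1 2-hydroxy-4-methoxybenzaldehyde
Product: 2 4-methoxy-2-(methoxymethoxy)benzaldehyde
Conditions: MOMCl, i-Pr2NEt, CH2Cl2, 0 °C to rt
Reagents that add atoms: chloromethyl methyl ether, COCCl
Why: O-alkylation of the only OH group (Williamson-type acetal formation); the hydrogen bond to the formyl group slows but does not prevent it, and the acetal is stable to every later step up to the final acid treatment.

Step 2
Reactants: 2 4-methoxy-2-(methoxymethoxy)benzaldehyde
Product: 4 4-methoxy-2-(methoxymethoxy)phenol, via aryl formate 3 (not isolated)
Conditions: mCPBA, CH2Cl2, rt; then K2CO3 (cat.), MeOH, rt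
Reagents that add atoms: 3-chloroperoxybenzoic acid, OOC(=O)c1cccc(Cl)c1
Why: Baeyer–Villiger oxidation; the aryl group with ortho and para oxygen donors migrates in preference to hydrogen, giving formate 3, which is methanolysed to phenol 4. The former formyl carbon is thereby replaced by the oxygen that will become the diaryl ether oxygen, para to OCH3.

Step 3
Reactants: 4 4-methoxy-2-(methoxymethoxy)phenol
Product: 6 2-hydroxy-5-methoxy-3-(methoxymethoxy)benzaldehyde, via hydroxymethylphenol magnesium salt 5 (not isolated)
Conditions: MgCl2, Et3N, (CH2O)n, MeCN, reflux; aq. citric acid work-up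
Reagents that add atoms: paraformaldehyde (reacting as formaldehyde), C=O
Why: Magnesium-mediated ortho-formylation (Casnati–Skattebøl): the magnesium phenoxide delivers formaldehyde to the ortho carbon through a six-membered chelate to give 5, which passes hydride to a second formaldehyde. Only one ortho position of 4 is free, so the aldehyde can only enter at the future C1.

Step 4
Reactants: 7 5-methylcyclohexane-1,3-dione
Product: 8 3-chloro-5-methylcyclohex-2-en-1-one (racemic)
Conditions: (COCl)2, DMF (cat.), CH2Cl2, 0 °C to rt
Reagents that add atoms: oxalyl chloride, ClC(=O)C(=O)Cl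
Why: Conversion of the enol of a 1,3-dione into the vinylogous acid chloride, a standard reaction of cyclohexane-1,3-diones; 7 is symmetrical, so a single chloroenone forms.

Step 5
Reactants: 6 2-hydroxy-5-methoxy-3-(methoxymethoxy)benzaldehyde, 8 3-chloro-5-methylcyclohex-2-en-1-one
Product: 9 5-methoxy-3-(methoxymethoxy)-2-[(5-methyl-3-oxocyclohex-1-en-1-yl)oxy]benzaldehyde
Conditions: K2CO3, DMF, 60 °C
Reagents that add atoms: none
Why: The potassium phenoxide of 6 adds through oxygen to the β-carbon C1' of chloroenone 8 and the resulting enolate expels chloride (addition–elimination at an sp2 carbon), which forms the C2–O–C1' bond of the target as a vinylogous ester. The closest known reaction type is the carbonate-mediated substitution of 3-chlorocyclohex-2-enones by phenols to give 3-aryloxycyclohexenones. No ring is closed and no stereocentre is made; the racemic C5' centre of 8 is carried along and disappears in step 8. The step needs exclusive reaction at the hindered O2: this is the only free oxygen because O3 is capped, it is the formyl-conjugated and therefore most acidic phenol so that K2CO3 ionises it fully, and attack on a trigonal carbon from above the enone plane tolerates the two ortho groups far better than an anionic σ-adduct on an arene or a metal-centred coupling would. It also needs the formyl group to stay untouched: it has no α-hydrogen, and loss of chloride from the adduct enolate should be much faster than aldol addition to the neighbouring aldehyde. In one operation the step joins both halves of the molecule and sets the whole substitution pattern of ring B (O at C1', O at C3', CH3 at C5') from a one-step derivative of a commodity dione.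

Step 6
Reactants: 9 5-methoxy-3-(methoxymethoxy)-2-[(5-methyl-3-oxocyclohex-1-en-1-yl)oxy]benzaldehyde
Product: 10 3-[2-(hydroxymethyl)-4-methoxy-6-(methoxymethoxy)phenoxy]-5-methylcyclohex-2-en-1-one
Conditions: NaBH4, MeOH/THF, −40 °C; AcOH quench
Reagents that add atoms: none
Why: Chemoselective borohydride reduction; the aryl aldehyde is far more electrophilic than the carbonyl of a vinylogous ester. Low temperature and an acidic quench keep the new benzylic alkoxide from adding to C1'.

Step 7
Reactants: 10 3-[2-(hydroxymethyl)-4-methoxy-6-(methoxymethoxy)phenoxy]-5-methylcyclohex-2-en-1-one, 11 hexadecanoyl chloride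
Product: 12 [5-methoxy-3-(methoxymethoxy)-2-[(5-methyl-3-oxocyclohex-1-en-1-yl)oxy]phenyl]methyl hexadecanoate
Conditions: Et3N, DMAP (cat.), CH2Cl2, 0 °C
Reagents that add atoms: none
Why: DMAP-catalysed acylation of a primary alcohol by an acid chloride; no phenol is free at this stage (O3 is an acetal, the C3' oxygen is still a ketone), so the acyl group has only one place to go.

Step 8
Reactants: 12 [5-methoxy-3-(methoxymethoxy)-2-[(5-methyl-3-oxocyclohex-1-en-1-yl)oxy]phenyl]methyl hexadecanoate
Product: 15 [2-(3-hydroxy-5-methylphenoxy)-5-methoxy-3-(methoxymethoxy)phenyl]methyl hexadecanoate, via silyl dienol ether 13 (not isolated), via cross-conjugated dienone 14 (not isolated)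
Conditions: LiN(SiMe3)2, Me3SiCl, THF, −78 °C; solvent change; then Pd(OAc)2, MeCN, rt
Reagents that add atoms: chlorotrimethylsilane, C[Si](C)(C)Cl (its silyl group is held only in 13 and is lost again on the way to 15)
Why: Saegusa–Ito oxidation: kinetic deprotonation of the vinylogous ester at C4' with silylation in the flask gives 13, Pd(OAc)2 forms the palladium enolate, and β-hydride elimination of the C5'–H gives dienone 14, which tautomerises to the phenol, so ring B becomes aromatic. The ketone α'-hydrogens are several pK units more acidic than those next to the ester carbonyl, and enolisation towards C6' instead would lead to the same phenol.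

Step 9
Reactants: 15 [2-(3-hydroxy-5-methylphenoxy)-5-methoxy-3-(methoxymethoxy)phenyl]methyl hexadecanoate
Product: 16 betaethrin H, [3-hydroxy-2-(3-hydroxy-5-methylphenoxy)-5-methoxyphenyl]methyl hexadecanoate
Conditions: aq. HCl (3 M), THF, 35 °C
Reagents that add atoms: none
Why: Acid hydrolysis of a phenolic methoxymethyl acetal, which proceeds under dilute aqueous acid. The primary benzylic ester has only one ortho aryloxy donor and should neither ionise nor hydrolyse under these conditions.

## Compound list

1 | 2-hydroxy-4-methoxybenzaldehyde | COc1ccc(C=O)c(O)c1 | starting material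
2 | 4-methoxy-2-(methoxymethoxy)benzaldehyde | COCOc1cc(OC)ccc1C=O | intermediate
3 | 4-methoxy-2-(methoxymethoxy)phenyl formate | COCOc1cc(OC)ccc1OC=O | intermediate (not isolated)
4 | 4-methoxy-2-(methoxymethoxy)phenol | COCOc1cc(OC)ccc1O | intermediate
5 | 2-(hydroxymethyl)-4-methoxy-6-(methoxymethoxy)phenol (formed as its magnesium salt) | COCOc1cc(OC)cc(CO)c1O | intermediate (not isolated)
6 | 2-hydroxy-5-methoxy-3-(methoxymethoxy)benzaldehyde | COCOc1cc(OC)cc(C=O)c1O | intermediate
7 | 5-methylcyclohexane-1,3-dione | CC1CC(=O)CC(=O)C1 | starting material
8 | 3-chloro-5-methylcyclohex-2-en-1-one (racemic) | CC1CC(Cl)=CC(=O)C1 | intermediate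
9 | 5-methoxy-3-(methoxymethoxy)-2-[(5-methyl-3-oxocyclohex-1-en-1-yl)oxy]benzaldehyde (racemic) | COCOc1cc(OC)cc(C=O)c1OC1=CC(=O)CC(C)C1 | intermediate
10 | 3-[2-(hydroxymethyl)-4-methoxy-6-(methoxymethoxy)phenoxy]-5-methylcyclohex-2-en-1-one (racemic) | COCOc1cc(OC)cc(CO)c1OC1=CC(=O)CC(C)C1 | intermediate
11 | hexadecanoyl chloride (palmitoyl chloride) | CCCCCCCCCCCCCCCC(=O)Cl | starting material
12 | [5-methoxy-3-(methoxymethoxy)-2-[(5-methyl-3-oxocyclohex-1-en-1-yl)oxy]phenyl]methyl hexadecanoate (racemic) | CCCCCCCCCCCCCCCC(=O)OCc1cc(OC)cc(OCOC)c1OC1=CC(=O)CC(C)C1 | intermediate
13 | [5-methoxy-3-(methoxymethoxy)-2-[[5-methyl-3-(trimethylsilyloxy)cyclohexa-1,3-dien-1-yl]oxy]phenyl]methyl hexadecanoate (racemic) | CCCCCCCCCCCCCCCC(=O)OCc1cc(OC)cc(OCOC)c1OC1=CC(O[Si](C)(C)C)=CC(C)C1 | intermediate (not isolated)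
14 | [5-methoxy-3-(methoxymethoxy)-2-[(5-methyl-3-oxocyclohexa-1,4-dien-1-yl)oxy]phenyl]methyl hexadecanoate | CCCCCCCCCCCCCCCC(=O)OCc1cc(OC)cc(OCOC)c1OC1=CC(=O)C=C(C)C1 | intermediate (not isolated)
15 | [2-(3-hydroxy-5-methylphenoxy)-5-methoxy-3-(methoxymethoxy)phenyl]methyl hexadecanoate | CCCCCCCCCCCCCCCC(=O)OCc1cc(OC)cc(OCOC)c1Oc1cc(C)cc(O)c1 | intermediate
16 | betaethrin H, [3-hydroxy-2-(3-hydroxy-5-methylphenoxy)-5-methoxyphenyl]methyl hexadecanoate | CCCCCCCCCCCCCCCC(=O)OCc1cc(OC)cc(O)c1Oc1cc(C)cc(O)c1 | target

## Step count and least certain steps

Total step count: 9. Longest linear sequence: 8 steps (steps 1, 2, 3, 5, 6, 7, 8, 9, from 1 to 16); step 4 is a one-step side branch.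

**Step 5 (key step).** The phenoxide of 6 is flanked on both sides and stabilised by the ortho-formyl group, so O-attack on 8 may be slow enough for hydrolysis of 8 back to 7 (carbonate and traces of water) to compete. The enolate formed on addition may also close onto the neighbouring formyl carbon in a six-membered aldol-type cyclisation before chloride leaves. The fallback gives up the non-aromatic ring B and uses known copper chemistry. It sets out from 6. Commercial 3-bromo-5-methylphenol is capped with MOMCl/i-Pr2NEt to give 1-bromo-3-(methoxymethoxy)-5-methylbenzene F1. F1 is coupled with 6 in an Ullmann-type etherification (CuI, picolinic acid, K3PO4, DMSO, 90 °C) to give 5-methoxy-3-(methoxymethoxy)-2-[3-(methoxymethoxy)-5-methylphenoxy]benzaldehyde F2. Reduction with NaBH4 gives [5-methoxy-3-(methoxymethoxy)-2-[3-(methoxymethoxy)-5-methylphenoxy]phenyl]methanol F3, and acylation with 11 (Et3N, DMAP) gives [5-methoxy-3-(methoxymethoxy)-2-[3-(methoxymethoxy)-5-methylphenoxy]phenyl]methyl hexadecanoate F4. The conditions of step 9 then remove both acetals, and the route is rejoined at 16.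

**Step 8.** The silyl dienol ether 13 may be protodesilylated by the acetic acid released (return to 12), β-hydride elimination may stall, and the amide base may partly deprotonate next to the ester carbonyl. The fallback replaces palladium by a selenoxide syn-elimination and sets out from 12. LiN(SiMe3)2 in THF at −78 °C followed by PhSeCl gives [5-methoxy-3-(methoxymethoxy)-2-[(5-methyl-3-oxo-4-(phenylselanyl)cyclohex-1-en-1-yl)oxy]phenyl]methyl hexadecanoate F5. Oxidation with H2O2/pyridine in CH2Cl2 at 0 °C gives the selenoxide, which eliminates to 14 and tautomerises; the route is rejoined at 15.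

**Step 6.** The new benzylic alkoxide may add to C1' (six-membered spiro ketal) and expel the phenoxide, which moves the cyclohexenone from O2 to the benzylic oxygen; 1,2-reduction at C3' is a second possible leak. The fallback changes the order of events and sets out from 9. Palladium-catalysed aerobic dehydrogenation (Pd(O2CCF3)2, 2-(dimethylamino)pyridine, TsOH, O2, DMSO, 80 °C) first aromatizes ring B to 2-(3-hydroxy-5-methylphenoxy)-5-methoxy-3-(methoxymethoxy)benzaldehyde F6, whose diaryl ether cannot migrate. NaBH4 gives 3-[2-(hydroxymethyl)-4-methoxy-6-(methoxymethoxy)phenoxy]-5-methylphenol F7. Enzymatic acylation, which is selective for the aliphatic OH over the phenol (vinyl hexadecanoate, immobilised Candida antarctica lipase B, tert-butyl methyl ether, 45 °C), rejoins the route at 15.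

**Step 3.** The magnesium ion may be held in a chelate between the phenoxide and the acetal oxygens, which would slow delivery of formaldehyde and allow partial loss of the acetal at reflux. The fallback uses a boron template instead and sets out from 4. PhB(OH)2, (CH2O)n and catalytic EtCO2H in refluxing toluene with removal of water give 6-methoxy-8-(methoxymethoxy)-2-phenyl-4H-1,3,2-benzodioxaborinine F8. Exchange with propane-1,3-diol frees 5, here isolated as the free phenol, and MnO2 in CH2Cl2 oxidises its benzylic alcohol, rejoining the route at 6.

## Further compounds

F1 | step 5 | 1-bromo-3-(methoxymethoxy)-5-methylbenzene | COCOc1cc(C)cc(Br)c1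
F2 | step 5 | 5-methoxy-3-(methoxymethoxy)-2-[3-(methoxymethoxy)-5-methylphenoxy]benzaldehyde | COCOc1cc(OC)cc(C=O)c1Oc1cc(C)cc(OCOC)c1
F3 | step 5 | [5-methoxy-3-(methoxymethoxy)-2-[3-(methoxymethoxy)-5-methylphenoxy]phenyl]methanol | COCOc1cc(OC)cc(CO)c1Oc1cc(C)cc(OCOC)c1
F4 | step 5 | [5-methoxy-3-(methoxymethoxy)-2-[3-(methoxymethoxy)-5-methylphenoxy]phenyl]methyl hexadecanoate | CCCCCCCCCCCCCCCC(=O)OCc1cc(OC)cc(OCOC)c1Oc1cc(C)cc(OCOC)c1
F5 | step 8 | [5-methoxy-3-(methoxymethoxy)-2-[(5-methyl-3-oxo-4-(phenylselanyl)cyclohex-1-en-1-yl)oxy]phenyl]methyl hexadecanoate | CCCCCCCCCCCCCCCC(=O)OCc1cc(OC)cc(OCOC)c1OC1=CC(=O)C([Se]c2ccccc2)C(C)C1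
F6 | step 6 | 2-(3-hydroxy-5-methylphenoxy)-5-methoxy-3-(methoxymethoxy)benzaldehyde | COCOc1cc(OC)cc(C=O)c1Oc1cc(C)cc(O)c1
F7 | step 6 | 3-[2-(hydroxymethyl)-4-methoxy-6-(methoxymethoxy)phenoxy]-5-methylphenol | COCOc1cc(OC)cc(CO)c1Oc1cc(C)cc(O)c1
F8 | step 3 | 6-methoxy-8-(methoxymethoxy)-2-phenyl-4H-1,3,2-benzodioxaborinine | COCOc1cc(OC)cc2c1OB(OC2)c1ccccc1
A1 | alternative 1 | orcinol (5-methylbenzene-1,3-diol) | Cc1cc(O)cc(O)c1
A2 | alternative 1 | 3-(benzyloxy)-2-fluoro-5-methoxybenzaldehyde | COc1cc(C=O)c(F)c(OCc2ccccc2)c1
A3 | alternative 1 | 3-(benzyloxy)-2-(3-hydroxy-5-methylphenoxy)-5-methoxybenzaldehyde | COc1cc(C=O)c(Oc2cc(C)cc(O)c2)c(OCc2ccccc2)c1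
A4 | alternative 2 | 3-(benzyloxy)-5-methyl-2-(trimethylsilyl)phenyl trifluoromethanesulfonate | Cc1cc(OCc2ccccc2)c([Si](C)(C)C)c(OS(=O)(=O)C(F)(F)F)c1
A5 | alternative 2 | 2-[3-(benzyloxy)-5-methylphenoxy]-5-methoxy-3-(methoxymethoxy)benzaldehyde | COCOc1cc(OC)cc(C=O)c1Oc1cc(C)cc(OCc2ccccc2)c1
A6 | alternative 3 | 2,6-dimethyl-4H-pyran-4-one | CC1=CC(=O)C=C(C)O1
A7 | alternative 3 | 4-[2-formyl-4-methoxy-6-(methoxymethoxy)phenoxy]-2,6-dimethylpyrylium trifluoromethanesulfonate | COCOc1cc(OC)cc(C=O)c1Oc1cc(C)[o+]c(C)c1.[O-]S(=O)(=O)C(F)(F)F
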